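**Retrosynthetic overview**

1. C40 is cut into a C15 phosphonium salt (oxabicyclic end), the C10 dialdehyde and a C15 dienal (triol end); two Wittig reactions join them, C11=C12 first and C11′=C12′ last.
2. Both C15 units come from one carbocycle (ring atoms C1–C6, vinyl C7=C8 on C6). The triol end follows by 3-OH-directed epoxidation of the C5 methylidene, inversion at C3 and hydride; the oxabicyclic end by SN2 closure of O6 onto C3 and exo hydration at C5; both side chains by Heck coupling.
3. The carbocycle comes from an acyclic dienol carbamate in a tandem oxy-Cope/type 2 carbonyl-ene step that makes C1–C6 and C3–C4 and cleaves a sacrificial C3–C8 bond. The dienol comes from a homoaldol addition of a chiral dienyl carbamate to 3-methylbut-2-enal.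
4. Enabling feature: in the six-membered triol ring the C3 carbinol lies γ to the bond between the gem-dimethyl carbon C1 and the quaternary carbinol C6 (which carries the C7=C8 vinyl unit), and C5 carries a methyl beside the C4 methylene. This is a 3-oxido-1,5-diene retron (C1=C2–C3(O)–C8–C7=C6) joined to a homoallylic-alcohol (ene) retron (C3=O + C4=C5–CH3).
5. Ring order: the six-membered carbocycle (step 4, used for both ends), then the oxolane bridge of the 7-oxabicyclo[2.2.1]heptane (step 14).

Key step: step 4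

Remark (numbering): carotenoid locants are used for ring intermediates: C1 gem-dimethyl carbon, C3 secondary carbinol, C5 methyl-bearing carbon (its methyl is C18), C6 chain-bearing carbinol, C7/C8 the vinyl carbons on C6.
Remark (step 1): (+)-MIB (3-exo-morpholinoisoborneol) is assumed to give the (R)-alcohol, by analogy with (−)-MIB giving (S)-carbinols when the aldehyde residue outranks the transferred group; otherwise the other ligand enantiomer is taken.
Remark (step 3): the usual course of such homoaldol reactions is assumed: deprotonation with retention, lithium-to-titanium exchange with inversion, suprafacial γ-addition through a closed chair.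
Remark (step 19): (2E,4E,6E)-2,7-dimethylocta-2,4,6-trienedial is treated as a commercial C10 building block.

Step 1
Reactants: 1 2-methylprop-2-enal (methacrolein); 2 ethenylmagnesium bromide
Product: 4 (3R)-2-methylpenta-1,4-dien-3-ol, via diethenylzinc 3 (not isolated)
Conditions: 2, ZnCl2, THF–PhMe, 0 °C; N,N,N′,N′-tetraethylethylenediamine; (+)-MIB (10 mol %), then 1, −20 → 0 °C; aq. NH4Cl
Reagents that add atoms: none
Why: Amino-alcohol-catalysed enantioselective addition of an alkenylzinc reagent to an aldehyde, in which the chiral zinc aminoalkoxide delivers the vinyl group to one face of the formyl group and so sets the carbinol centre (later C6) as R, while the diamine sequesters the magnesium salts that would drive the racemic background addition.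

Step 2
Reactants: 4 (3R)-2-methylpenta-1,4-dien-3-ol
Product: 5 (3R)-2-methylpenta-1,4-dien-3-yl N,N-di(propan-2-yl)carbamate
Conditions: NaH, THF, 0 °C; iPr2NCOCl, reflux
Reagents that add atoms: N,N-diisopropylcarbamoyl chloride, CC(C)N(C(C)C)C(Cl)=O
Why: O-Carbamoylation of the sodium alkoxide (acyl substitution), which leaves the stereocentre untouched and installs the directing and activating group for the next step.

Step 3
Reactants: 5 (3R)-2-methylpenta-1,4-dien-3-yl N,N-di(propan-2-yl)carbamate; 6 3-methylbut-2-enal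
Product: 9 (3Z,6R)-6-hydroxy-2,8-dimethylnona-1,3,7-trien-3-yl N,N-di(propan-2-yl)carbamate, via lithium compound 7 (not isolated), via titanium compound 8 (not isolated)
Conditions: n-BuLi, TMEDA, Et2O, −78 °C; Ti(OiPr)4, −78 °C; 6, −78 °C; aq. HCl
Reagents that add atoms: none
Why: Homoaldol reaction of a metalated 2-alkenyl carbamate, in which carbamate-directed deprotonation (retention), lithium-to-titanium exchange (inversion) and γ-attack through a closed chair (carbamoyloxy group pseudo-axial, aldehyde residue pseudo-equatorial) should transfer the chirality of 5 to the new C3 carbinol (R) and fix the (Z)-enol carbamate, attack through the unsubstituted vinyl arm being preferred because the isopropenyl arm would have to form a tetrasubstituted enol carbamate.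

Step 4
Reactants: 9 (3Z,6R)-6-hydroxy-2,8-dimethylnona-1,3,7-trien-3-yl N,N-di(propan-2-yl)carbamate
Product: 12 (1S,4S)-1-ethenyl-4-hydroxy-2,2-dimethyl-6-methylidenecyclohexyl N,N-di(propan-2-yl)carbamate, via potassium enolate 10 (not isolated), via aldehyde 11 (not isolated)
Conditions: KN(SiMe3)2, 18-crown-6, PhMe, −40 → 0 °C; AcOH (1 equiv), −78 °C; Me2AlCl (excess), PhMe–CH2Cl2, −78 → −30 °C, same flask; aq. HCl
Reagents that add atoms: none
Why: Proposed new method: the potassium alkoxide of 9 should undergo an anion-accelerated oxy-Cope ([3,3]) shift of the C1=C2–C3(O−)–C8–C7=C6 array, which joins C1 to C6, cleaves the sacrificial C3–C8 bond and gives enolate 10, and after protonation to aldehyde 11 the Me2AlCl-activated C3=O is attacked by C4 of the isopropenyl group in a type 2 intramolecular carbonyl-ene reaction with transfer of a C18 hydrogen to oxygen, which makes C3–C4. The closest known reaction types are the anionic oxy-Cope rearrangement, the Lewis-acid type 2 carbonyl-ene cyclisation of 5-methylhex-5-enals to 3-methylidenecyclohexanols and the thermal tandem oxy-Cope/transannular ene reaction of 1,2-dialkenylcyclohexanols, whereas their union on an acyclic dienol with creation of two adjacent fully substituted carbons has not been shown. The six-membered carbocycle closes through the C3–C4 bond in a 6-endo mode with respect to the C4=C5 alkene (carbonyl exocyclic) by way of a bicyclo[3.3.1]-like ene transition state. C6 is set by 1,3-chirality transfer from C3 of 9 through a chair in which the oxido group is equatorial (the axial alternative clashes with the Z-methyl on C1) and the (Z)-carbamoyloxy group axial, so that C1 takes the place formerly held by the hydrogen of 5 (6S); the new C3 centre is set by C6, because the aluminium-bound oxygen must be axial to reach C18–H while the carbamoyloxy group is axial on the opposite face to escape allylic strain with the emerging methylidene, which should give the 3,6-trans alcohol (3S). The step needs periselectivity for the [3,3] shift over fragmentation back to 6 and over O-to-O carbamoyl transfer, which the low temperature and the hindered diisopropylcarbamoyl group should secure, and chemoselectivity between the two alkenes on C6, which is secured because only the isopropenyl group has an allylic hydrogen and a 1,1-disubstituted terminus.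

Step 5
Reactants: 12 (1S,4S)-1-ethenyl-4-hydroxy-2,2-dimethyl-6-methylidenecyclohexyl N,N-di(propan-2-yl)carbamate
Product: 13 (3R,4S,7S)-4-ethenyl-7-hydroxy-5,5-dimethyl-1-oxaspiro[2.5]octan-4-yl N,N-di(propan-2-yl)carbamate
Conditions: VO(acac)2 (cat.), t-BuOOH, CH2Cl2, 0 °C → rt
Reagents that add atoms: tert-butyl hydroperoxide, CC(C)(C)OO
Why: Hydroxyl-directed epoxidation of a homoallylic alcohol, in which the vanadium alkoxide of the axial 3-OH delivers oxygen to its own face of the C5 methylidene and so sets the spiro centre with oxygen cis to O3 and trans to the 6-carbamoyloxy group, the C6 vinyl group being too remote to be reached.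

Step 6
Reactants: 13 (3R,4S,7S)-4-ethenyl-7-hydroxy-5,5-dimethyl-1-oxaspiro[2.5]octan-4-yl N,N-di(propan-2-yl)carbamate
Product: 14 (3R,4S,7R)-4-{[di(propan-2-yl)carbamoyl]oxy}-4-ethenyl-5,5-dimethyl-1-oxaspiro[2.5]octan-7-yl benzoate
Conditions: PhCO2H, PPh3, iPrO2CN=NCO2iPr, THF, 0 °C → rt
Reagents that add atoms: benzoic acid, OC(=O)c1ccccc1
Why: Mitsunobu esterification with SN2 inversion at the unhindered secondary C3, which turns the (S)-carbinol into the (R)-benzoate now cis to O6, the tertiary carbamate and the epoxide taking no part.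

Step 7
Reactants: 14 (3R,4S,7R)-4-{[di(propan-2-yl)carbamoyl]oxy}-4-ethenyl-5,5-dimethyl-1-oxaspiro[2.5]octan-7-yl benzoate
Product: 15 (1S,2S,4R)-1-ethenyl-2,6,6-trimethylcyclohexane-1,2,4-triol
Conditions: LiAlH4, THF, 0 °C → reflux; aq. NaOH
Reagents that add atoms: none
Why: Hydride reduction in which the 2,2-disubstituted epoxide is opened first at its unhindered CH2 (C18) to give the C5 tertiary alcohol with retained configuration, and the benzoate and the diisopropylcarbamate are then cleaved reductively, no stereocentre being touched.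

Step 8
Reactants: 16 ethyl 3-oxobutanoate
Product: 17 ethyl (2E)-3-{[(trifluoromethyl)sulfonyl]oxy}but-2-enoate
Conditions: Tf2O, aq. Me4NOH, hexanes, 5 °C
Reagents that add atoms: trifluoromethanesulfonic anhydride, O=S(=O)(OS(=O)(=O)C(F)(F)F)C(F)(F)F
Why: O-Sulfonylation of the β-keto ester enolate, in which the non-chelating tetramethylammonium counter-ion should give the (E)-enol triflate with the triflate trans to the ester.

Step 9
Reactants: 15 (1S,2S,4R)-1-ethenyl-2,6,6-trimethylcyclohexane-1,2,4-triol; 17 ethyl (2E)-3-{[(trifluoromethyl)sulfonyl]oxy}but-2-enoate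
Product: 18 ethyl (2E,4E)-3-methyl-5-[(1S,2S,4R)-1,2,4-trihydroxy-2,6,6-trimethylcyclohexyl]penta-2,4-dienoate
Conditions: Pd(OAc)2 (cat.), PPh3, LiCl, Et3N, DMF, 70 °C
Reagents that add atoms: none
Why: Heck reaction of an alkenyl triflate with a terminal alkene, in which carbopalladation occurs at the unhindered C8, β-hydride elimination can only take place away from quaternary C6 and gives the (7E)-diene, and the triflate geometry is retained as 9E.

Step 10
Reactants: 18 ethyl (2E,4E)-3-methyl-5-[(1S,2S,4R)-1,2,4-trihydroxy-2,6,6-trimethylcyclohexyl]penta-2,4-dienoate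
Product: 19 (1S,2S,4R)-1-[(1E,3E)-5-hydroxy-3-methylpenta-1,3-dien-1-yl]-2,6,6-trimethylcyclohexane-1,2,4-triol
Conditions: iBu2AlH (excess), CH2Cl2, −78 → 0 °C; aq. NaOH
Reagents that add atoms: none
Why: Hydride 1,2-reduction of the conjugated ester to the primary allylic alcohol, which affects neither the diene geometry nor any stereocentre.

Step 11
Reactants: 19 (1S,2S,4R)-1-[(1E,3E)-5-hydroxy-3-methylpenta-1,3-dien-1-yl]-2,6,6-trimethylcyclohexane-1,2,4-triol
Product: 20 (2E,4E)-3-methyl-5-[(1S,2S,4R)-1,2,4-trihydroxy-2,6,6-trimethylcyclohexyl]penta-2,4-dienal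
Conditions: MnO2, CH2Cl2, rt
Reagents that add atoms: none
Why: Chemoselective MnO2 oxidation of the primary dienylic alcohol, since the secondary 3-OH is not allylic and the tertiary alcohols cannot be oxidised.

Step 12
Reactants: 12 (1S,4S)-1-ethenyl-4-hydroxy-2,2-dimethyl-6-methylidenecyclohexyl N,N-di(propan-2-yl)carbamate
Product: 21 (1S,4S)-1-ethenyl-2,2-dimethyl-6-methylidenecyclohexane-1,4-diol
Conditions: LiAlH4, THF, reflux; aq. NaOH
Reagents that add atoms: none
Why: Reductive cleavage of the N,N-diisopropylcarbamate, which frees the tertiary 6-OH without touching a stereocentre.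

Step 13
Reactants: 21 (1S,4S)-1-ethenyl-2,2-dimethyl-6-methylidenecyclohexane-1,4-diol
Product: 22 (1S,4S)-4-ethenyl-4-hydroxy-3,3-dimethyl-5-methylidenecyclohexyl methanesulfonate
Conditions: MeSO2Cl, Et3N, CH2Cl2, −20 °C
Reagents that add atoms: methanesulfonyl chloride, CS(Cl)(=O)=O
Why: Selective O-sulfonylation of the secondary alcohol over the hindered tertiary allylic alcohol, with retention at C3.

Step 14
Reactants: 22 (1S,4S)-4-ethenyl-4-hydroxy-3,3-dimethyl-5-methylidenecyclohexyl methanesulfonate
Product: 23 (1S,4R)-1-ethenyl-2,2-dimethyl-6-methylidene-7-oxabicyclo[2.2.1]heptane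
Conditions: NaH, THF, 0 °C → reflux
Reagents that add atoms: none
Why: Intramolecular Williamson etherification in which the tertiary C6 alkoxide displaces the trans-disposed C3 mesylate through a boat conformer (SN2, inversion at C3, 5-exo-tet closure of the oxolane bridge), the gem-dimethyl group and the quaternary C6 favouring closure.

Step 15
Reactants: 23 (1S,4R)-1-ethenyl-2,2-dimethyl-6-methylidene-7-oxabicyclo[2.2.1]heptane
Product: 25 (1S,2R,4R)-1-ethenyl-2,6,6-trimethyl-7-oxabicyclo[2.2.1]heptan-2-ol, via organomercurial 24 (not isolated)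
Conditions: Hg(OAc)2, THF–H2O, rt; NaBH4, aq. NaOH, 0 °C
Reagents that add atoms: water, O
Why: Markovnikov oxymercuration–demercuration of the 1,1-disubstituted exocyclic alkene, in which water should attack C5 from the exo face (the endo face is shielded by the endo methyl on C1) to give the exo tertiary alcohol (5R, methyl endo), the hindered monosubstituted vinyl group on the bridgehead reacting more slowly.

Step 16
Reactants: 25 (1S,2R,4R)-1-ethenyl-2,6,6-trimethyl-7-oxabicyclo[2.2.1]heptan-2-ol; 17 ethyl (2E)-3-{[(trifluoromethyl)sulfonyl]oxy}but-2-enoate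
Product: 26 ethyl (2E,4E)-5-[(1S,2R,4R)-2-hydroxy-2,6,6-trimethyl-7-oxabicyclo[2.2.1]heptan-1-yl]-3-methylpenta-2,4-dienoate
Conditions: Pd(OAc)2 (cat.), PPh3, LiCl, Et3N, DMF, 70 °C
Reagents that add atoms: none
Why: Heck reaction as in step 9, with bond formation at the terminal C8 and β-hydride elimination to the (7E,9E)-dienoate.

Step 17
Reactants: 26 ethyl (2E,4E)-5-[(1S,2R,4R)-2-hydroxy-2,6,6-trimethyl-7-oxabicyclo[2.2.1]heptan-1-yl]-3-methylpenta-2,4-dienoate
Product: 27 (1S,2R,4R)-1-[(1E,3E)-5-hydroxy-3-methylpenta-1,3-dien-1-yl]-2,6,6-trimethyl-7-oxabicyclo[2.2.1]heptan-2-ol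
Conditions: iBu2AlH (excess), CH2Cl2, −78 → 0 °C; aq. NaOH
Reagents that add atoms: none
Why: Hydride 1,2-reduction of the conjugated ester to the primary allylic alcohol, without change of geometry or configuration.

Step 18
Reactants: 27 (1S,2R,4R)-1-[(1E,3E)-5-hydroxy-3-methylpenta-1,3-dien-1-yl]-2,6,6-trimethyl-7-oxabicyclo[2.2.1]heptan-2-ol
Product: 28 {(2E,4E)-5-[(1S,2R,4R)-2-hydroxy-2,6,6-trimethyl-7-oxabicyclo[2.2.1]heptan-1-yl]-3-methylpenta-2,4-dien-1-yl}(triphenyl)phosphonium bromide
Conditions: PPh3·HBr, MeOH, rt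
Reagents that add atoms: triphenylphosphine hydrobromide, c1ccccc1[PH+](c1ccccc1)c1ccccc1.[Br-]
Why: Acid-mediated substitution of the primary dienylic alcohol by triphenylphosphine (allylic phosphonium salt formation), the non-allylic tertiary alcohol being inert.

Step 19
Reactants: 28 the C15 phosphonium bromide of step 18; 29 (2E,4E,6E)-2,7-dimethylocta-2,4,6-trienedial
Product: 30 (2E,4E,6E,8E,10E,12E)-13-[(1S,2R,4R)-2-hydroxy-2,6,6-trimethyl-7-oxabicyclo[2.2.1]heptan-1-yl]-2,7,11-trimethyltrideca-2,4,6,8,10,12-hexaenal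
Conditions: NaOMe, CH2Cl2–MeOH, 0 °C → rt, 29 in excess; then heptane, reflux (Z → E)
Reagents that add atoms: none
Why: Wittig olefination of the semi-stabilised ylide with one formyl group of the dialdehyde kept in excess, the new C11=C12 bond being equilibrated thermally to E.

Step 20
Reactants: 30 the C25 hexaenal of step 19
Product: 31 (2E,4E,6E,8E,10E,12E)-13-[(1S,2R,4R)-2-hydroxy-2,6,6-trimethyl-7-oxabicyclo[2.2.1]heptan-1-yl]-2,7,11-trimethyltrideca-2,4,6,8,10,12-hexaen-1-ol
Conditions: NaBH4, MeOH–CH2Cl2, 0 °C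
Reagents that add atoms: none
Why: Chemoselective 1,2-reduction of the polyenal by borohydride.

Step 21
Reactants: 31 the C25 hexaenol of step 20
Product: 32 [(2E,4E,6E,8E,10E,12E)-13-[(1S,2R,4R)-2-hydroxy-2,6,6-trimethyl-7-oxabicyclo[2.2.1]heptan-1-yl]-2,7,11-trimethyltrideca-2,4,6,8,10,12-hexaen-1-yl](triphenyl)phosphonium bromide
Conditions: PPh3·HBr, MeOH–CH2Cl2, rt
Reagents that add atoms: triphenylphosphine hydrobromide, c1ccccc1[PH+](c1ccccc1)c1ccccc1.[Br-]
Why: Allylic phosphonium salt formation from the primary polyenylic alcohol, as in step 18.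

Step 22
Reactants: 32 the C25 phosphonium bromide of step 21; 20 (2E,4E)-3-methyl-5-[(1S,2S,4R)-1,2,4-trihydroxy-2,6,6-trimethylcyclohexyl]penta-2,4-dienal
Product: 33 (3R,5R,6S,3′R,5′S,6′S)-3,6-epoxy-5,6,5′,6′-tetrahydro-β,β-carotene-5,3′,5′,6′-tetrol (target)
Conditions: NaOMe (excess), CH2Cl2–MeOH, rt; then EtOAc, reflux in the dark (Z → E)
Reagents that add atoms: none
Why: Wittig olefination that forms C11′=C12′ under basic conditions tolerated by the free hydroxyl groups and by the acid-sensitive tertiary allylic 6′-OH, followed by thermal equilibration to the all-E polyene.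

**Compound list**

1 | 2-methylprop-2-enal | CC(=C)C=O | starting material
2 | ethenylmagnesium bromide | C=C[Mg]Br | starting material
3 | diethenylzinc | C=C[Zn]C=C | intermediate
4 | (3R)-2-methylpenta-1,4-dien-3-ol | C=C[C@@H](O)C(C)=C | intermediate
5 | (3R)-2-methylpenta-1,4-dien-3-yl N,N-di(propan-2-yl)carbamate | C=C[C@@H](OC(=O)N(C(C)C)C(C)C)C(C)=C | intermediate
6 | 3-methylbut-2-enal | CC(C)=CC=O | starting material
7 | 3-lithio-2-methylpenta-1,4-dien-3-yl N,N-di(propan-2-yl)carbamate (lithium in the place of the hydrogen of 5) | C=C[C@@]([Li])(OC(=O)N(C(C)C)C(C)C)C(C)=C | intermediate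
8 | 2-methyl-3-[tri(propan-2-yloxy)titanio]penta-1,4-dien-3-yl N,N-di(propan-2-yl)carbamate (metal on the opposite face to 7) | C=C[C@]([Ti](OC(C)C)(OC(C)C)OC(C)C)(OC(=O)N(C(C)C)C(C)C)C(C)=C | intermediate
9 | (3Z,6R)-6-hydroxy-2,8-dimethylnona-1,3,7-trien-3-yl N,N-di(propan-2-yl)carbamate | CC(C)=C[C@H](O)C/C=C(\OC(=O)N(C(C)C)C(C)C)C(C)=C | intermediate
10 | potassium (E)-enolate of 11 | [K+].[O-]/C=C/C(C)(C)[C@@](OC(=O)N(C(C)C)C(C)C)(C=C)C(C)=C | intermediate
11 | (3R)-3-ethenyl-2,4,4-trimethyl-6-oxohex-1-en-3-yl N,N-di(propan-2-yl)carbamate | O=CCC(C)(C)[C@@](OC(=O)N(C(C)C)C(C)C)(C=C)C(C)=C | intermediate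
12 | (1S,4S)-1-ethenyl-4-hydroxy-2,2-dimethyl-6-methylidenecyclohexyl N,N-di(propan-2-yl)carbamate (3-OH trans to 6-O) | C=C[C@]1(OC(=O)N(C(C)C)C(C)C)C(C)(C)C[C@H](O)CC1=C | intermediate
13 | (3R,4S,7S)-4-ethenyl-7-hydroxy-5,5-dimethyl-1-oxaspiro[2.5]octan-4-yl N,N-di(propan-2-yl)carbamate | C=C[C@]1(OC(=O)N(C(C)C)C(C)C)C(C)(C)C[C@H](O)C[C@@]12CO2 | intermediate
14 | (3R,4S,7R)-4-{[di(propan-2-yl)carbamoyl]oxy}-4-ethenyl-5,5-dimethyl-1-oxaspiro[2.5]octan-7-yl benzoate | C=C[C@]1(OC(=O)N(C(C)C)C(C)C)C(C)(C)C[C@@H](OC(=O)c3ccccc3)C[C@@]12CO2 | intermediate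
15 | (1S,2S,4R)-1-ethenyl-2,6,6-trimethylcyclohexane-1,2,4-triol | C=C[C@]1(O)C(C)(C)C[C@@H](O)C[C@]1(C)O | intermediate
16 | ethyl 3-oxobutanoate | CCOC(=O)CC(C)=O | starting material
17 | ethyl (2E)-3-{[(trifluoromethyl)sulfonyl]oxy}but-2-enoate | CCOC(=O)/C=C(C)/OS(=O)(=O)C(F)(F)F | intermediate
18 | ethyl (2E,4E)-3-methyl-5-[(1S,2S,4R)-1,2,4-trihydroxy-2,6,6-trimethylcyclohexyl]penta-2,4-dienoate | CCOC(=O)/C=C(C)/C=C/[C@]1(O)C(C)(C)C[C@@H](O)C[C@]1(C)O | intermediate
19 | (1S,2S,4R)-1-[(1E,3E)-5-hydroxy-3-methylpenta-1,3-dien-1-yl]-2,6,6-trimethylcyclohexane-1,2,4-triol | OC/C=C(C)/C=C/[C@]1(O)C(C)(C)C[C@@H](O)C[C@]1(C)O | intermediate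
20 | (2E,4E)-3-methyl-5-[(1S,2S,4R)-1,2,4-trihydroxy-2,6,6-trimethylcyclohexyl]penta-2,4-dienal | O=C/C=C(C)/C=C/[C@]1(O)C(C)(C)C[C@@H](O)C[C@]1(C)O | intermediate
21 | (1S,4S)-1-ethenyl-2,2-dimethyl-6-methylidenecyclohexane-1,4-diol | C=C[C@]1(O)C(C)(C)C[C@H](O)CC1=C | intermediate
22 | (1S,4S)-4-ethenyl-4-hydroxy-3,3-dimethyl-5-methylidenecyclohexyl methanesulfonate | C=C[C@]1(O)C(C)(C)C[C@H](OS(C)(=O)=O)CC1=C | intermediate
23 | (1S,4R)-1-ethenyl-2,2-dimethyl-6-methylidene-7-oxabicyclo[2.2.1]heptane | C=C[C@]12O[C@H](CC1(C)C)CC2=C | intermediate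
24 | {[(1S,2R,4R)-1-ethenyl-2-hydroxy-6,6-dimethyl-7-oxabicyclo[2.2.1]heptan-2-yl]methyl}mercury acetate | C=C[C@]12O[C@H](CC1(C)C)C[C@@]2(C[Hg]OC(C)=O)O | intermediate
25 | (1S,2R,4R)-1-ethenyl-2,6,6-trimethyl-7-oxabicyclo[2.2.1]heptan-2-ol (2-OH exo) | C=C[C@]12O[C@H](CC1(C)C)C[C@@]2(C)O | intermediate
26 | ethyl (2E,4E)-5-[(1S,2R,4R)-2-hydroxy-2,6,6-trimethyl-7-oxabicyclo[2.2.1]heptan-1-yl]-3-methylpenta-2,4-dienoate | CCOC(=O)/C=C(C)/C=C/[C@]12O[C@H](CC1(C)C)C[C@@]2(C)O | intermediate
27 | (1S,2R,4R)-1-[(1E,3E)-5-hydroxy-3-methylpenta-1,3-dien-1-yl]-2,6,6-trimethyl-7-oxabicyclo[2.2.1]heptan-2-ol | OC/C=C(C)/C=C/[C@]12O[C@H](CC1(C)C)C[C@@]2(C)O | intermediate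
28 | {(2E,4E)-5-[(1S,2R,4R)-2-hydroxy-2,6,6-trimethyl-7-oxabicyclo[2.2.1]heptan-1-yl]-3-methylpenta-2,4-dien-1-yl}(triphenyl)phosphonium bromide | [Br-].c1ccccc1[P+](c1ccccc1)(c1ccccc1)C/C=C(C)/C=C/[C@]23O[C@H](CC2(C)C)C[C@@]3(C)O | intermediate
29 | (2E,4E,6E)-2,7-dimethylocta-2,4,6-trienedial | O=C/C(C)=C/C=C/C=C(C)/C=O | starting material
30 | (2E,4E,6E,8E,10E,12E)-13-[(1S,2R,4R)-2-hydroxy-2,6,6-trimethyl-7-oxabicyclo[2.2.1]heptan-1-yl]-2,7,11-trimethyltrideca-2,4,6,8,10,12-hexaenal | CC(/C=C/C=C(C)/C=C/[C@]12O[C@H](CC1(C)C)C[C@@]2(C)O)=C\C=C\C=C(C)\C=O | intermediate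
31 | (2E,4E,6E,8E,10E,12E)-13-[(1S,2R,4R)-2-hydroxy-2,6,6-trimethyl-7-oxabicyclo[2.2.1]heptan-1-yl]-2,7,11-trimethyltrideca-2,4,6,8,10,12-hexaen-1-ol | CC(/C=C/C=C(C)/C=C/[C@]12O[C@H](CC1(C)C)C[C@@]2(C)O)=C\C=C\C=C(C)\CO | intermediate
32 | [(2E,4E,6E,8E,10E,12E)-13-[(1S,2R,4R)-2-hydroxy-2,6,6-trimethyl-7-oxabicyclo[2.2.1]heptan-1-yl]-2,7,11-trimethyltrideca-2,4,6,8,10,12-hexaen-1-yl](triphenyl)phosphonium bromide | [Br-].CC(/C=C/C=C(C)/C=C/[C@]12O[C@H](CC1(C)C)C[C@@]2(C)O)=C\C=C\C=C(C)\C[P+](c3ccccc3)(c4ccccc4)c5ccccc5 | intermediate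
33 | (3R,5R,6S,3′R,5′S,6′S)-3,6-epoxy-5,6,5′,6′-tetrahydro-β,β-carotene-5,3′,5′,6′-tetrol | CC(/C=C/C=C(C)/C=C/[C@]12O[C@H](CC1(C)C)C[C@@]2(C)O)=C\C=C\C=C(C)\C=C\C=C(C)\C=C\[C@]1(O)C(C)(C)C[C@@H](O)C[C@]1(C)O | target

**Step count and risks**

Total step count: 22. Longest linear sequence: 15 steps (steps 1–4, 12–18, 19–21 and 22).

Step 4 (most likely to fail). The [3,3] shift has to join two fully substituted carbons. Transfer of the carbamoyl group from the enol oxygen to the C3 alkoxide, or reversal of the homoaldol addition (fragmentation into 6 and the delocalised carbamate anion), may outrun it. The switch from basic to Lewis-acidic conditions in one flask may also give incomplete ene closure or poor facial control at C3. The fallback sets out from 9 and returns at 12 and avoids the alkoxide altogether. Compound 9 is silylated (Me3SiCl, imidazole, DMF) to the trimethylsilyl ether F1. This is heated (PhMe, about 180 °C, sealed tube) in a neutral Cope rearrangement of a 3-silyloxy-1,5-diene to the silyl enol ether F2. K2CO3 in MeOH then liberates aldehyde 11, which is isolated and closed in a separate operation with Me2AlCl in CH2Cl2 at −78 °C (the classical Lewis-acid type 2 carbonyl-ene cyclisation) to give 12.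

Step 3. The doubly allylic lithium compound may lose its configuration before transmetalation, which would erode the chirality transfer, and the aldehyde may attack at the carbamate-bearing carbon. Leakage through the isopropenyl arm should be harmless, because that adduct is expected to rearrange in step 4 to the same aldehyde. The fallback sets out from 6 and returns at 9; it sets C3 by reagent control instead of chirality transfer. Prop-2-enyl N,N-diisopropylcarbamate F3 (from prop-2-en-1-ol and the carbamoyl chloride) is lithiated, titanated and added to 6 to give the racemic hydroxy enol carbamate F4. Dess–Martin oxidation gives the enone F5, and CBS reduction ((S)-2-methyl-CBS-oxazaborolidine, catecholborane) gives the (R)-alcohol F6. Double deprotonation (s-BuLi, TMEDA; alkoxide and vinylic carbon α to the carbamate), ZnCl2 and Negishi coupling with 2-bromopropene (Pd(PPh3)4) install the isopropenyl group with retention of the (Z) geometry and give 9.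

Step 14. E2 elimination of the secondary mesylate and the strain of the boat-shaped SN2 transition state may prevent closure of the oxolane bridge. The fallback sets out from 12 and returns at 23; it closes the same bond by SN1 at C6 with O3 as the nucleophile. Mitsunobu inversion of 12 with benzoic acid gives the inverted benzoate F7, and LiAlH4 removes both acyl groups to give the cis-1,4-diol F8. A trace of camphorsulfonic acid in CH2Cl2 at 0 °C should ionise the tertiary, doubly allylic C6–OH, and the cis-disposed 3-OH captures the cation from its own face to give 23.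

Further compounds
F1 | step 4 | (3Z,6R)-2,8-dimethyl-6-[(trimethylsilyl)oxy]nona-1,3,7-trien-3-yl N,N-di(propan-2-yl)carbamate | CC(C)=C[C@H](O[Si](C)(C)C)C/C=C(\OC(=O)N(C(C)C)C(C)C)C(C)=C
F2 | step 4 | (3R,5E)-3-ethenyl-2,4,4-trimethyl-6-[(trimethylsilyl)oxy]hexa-1,5-dien-3-yl N,N-di(propan-2-yl)carbamate | C[Si](C)(C)O/C=C/C(C)(C)[C@@](OC(=O)N(C(C)C)C(C)C)(C=C)C(C)=C
F3 | step 3 | prop-2-en-1-yl N,N-di(propan-2-yl)carbamate | C=CCOC(=O)N(C(C)C)C(C)C
F4 | step 3 | rac-(1Z)-4-hydroxy-6-methylhepta-1,5-dien-1-yl N,N-di(propan-2-yl)carbamate | CC(C)=CC(O)C/C=C\OC(=O)N(C(C)C)C(C)C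
F5 | step 3 | (1Z)-6-methyl-4-oxohepta-1,5-dien-1-yl N,N-di(propan-2-yl)carbamate | CC(C)=CC(=O)C/C=C\OC(=O)N(C(C)C)C(C)C
F6 | step 3 | (1Z,4R)-4-hydroxy-6-methylhepta-1,5-dien-1-yl N,N-di(propan-2-yl)carbamate | CC(C)=C[C@H](O)C/C=C\OC(=O)N(C(C)C)C(C)C
F7 | step 14 | (1R,4S)-4-{[di(propan-2-yl)carbamoyl]oxy}-4-ethenyl-3,3-dimethyl-5-methylidenecyclohexyl benzoate | C=C[C@]1(OC(=O)N(C(C)C)C(C)C)C(C)(C)C[C@@H](OC(=O)c2ccccc2)CC1=C
F8 | step 14 | (1S,4R)-1-ethenyl-2,2-dimethyl-6-methylidenecyclohexane-1,4-diol | C=C[C@]1(O)C(C)(C)C[C@@H](O)CC1=C
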